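Which species holds most of the substrate after 2.5 d in south-west and in north, and how much of it?

1. which of these there is most of at the end, counted by the substrate in it, south-west (double product / first product / substrate / trapped intermediate)
2. which of these there is most of at the end, counted by the substrate in it, north (double product / first product / substrate / trapped intermediate)
3. the largest of these amounts at the end, in percent of the substrate charged, south-west
4. the largest of these amounts at the end, in percent of the substrate charged, north

| flask | substrate | reagent | capture agent | temperature | remark | time |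
|---|---|---|---|---|---|---|
| Friday's | 1.1 M | 1.32 M | 0.037 M | 22 °C | run made earlier |  |
| Saturday's | 1.1 M | 1.32 M | 0.083 M | 37 °C | run made earlier |  |
| south-west | 1.1 M | 1.32 M | 0.0550 M | 25 °C |  | 2.5 d |
| north | 1.1 M | 1.32 M | 0.0550 M | 33 °C |  | 2.5 d |

Friday's run (percent of the substrate charged)

| time / d | tris adduct / % | trapped intermediate / % | first product / % | substrate / % | double product / % |
|---|---|---|---|---|---|
| 0.417 | 0.1 | 0.7 | 7.9 | 89.9 | 0 |
| 0.833 | 1.0 | 0 | 15.8 | 84.6 | 0 |
| 1.25 | 1.2 | 0 | 23.8 | 78.1 | 0 |
| 1.67 | 0 | 0 | 26.4 | 72.0 | 0 |
| 2.00 | 1.4 | 1.0 | 30.1 | 68.5 | 0 |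
| 2.50 | 0 | 0.7 | 38.3 | 63.2 | 0.5 |
| 3.00 | 1.1 | 0 | 39.7 | 56.6 | 0 |

Saturday's run (percent of the substrate charged)

| time / h | tris adduct / % | trapped intermediate / % | first product / % | substrate / % | double product / % |
|---|---|---|---|---|---|
| 2.00 | 0.5 | 0.1 | 6.6 | 91.5 | 0.8 |
| 6.00 | 0 | 0.9 | 21.0 | 80.0 | 0 |
| 12.0 | 1.5 | 0.7 | 33.4 | 65.4 | 0 |
| 15.0 | 0 | 2.8 | 38.1 | 59.6 | 0.7 |
| 20.0 | 2.1 | 2.7 | 41.9 | 51.4 | 1.0 |
| 30.0 | 0.5 | 5.2 | 51.0 | 42.1 | 2.4 |
| 40.0 | 1.6 | 6.5 | 56.9 | 33.7 | 2.9 |

(readings scatter by 1 percentage point)



Each new flask has a neighbour among the runs: south-west resembles the last row of Friday's run, and north the last row of Saturday's. All of them charge 1.1 M substrate and 1.32 M reagent, so for the substrate I compare rate constant and time. If each substrate takes one reagent, the integrated second-order law applied to those rows gives readings of 0.182 M⁻¹ d⁻¹ for Friday's and 0.773 M⁻¹ d⁻¹ for Saturday's, each carrying the scatter of its row. Interpolating the logarithm in temperature, I get 0.243 M⁻¹ d⁻¹ for south-west and 0.526 M⁻¹ d⁻¹ for north.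

For south-west, rate constant times reagent as charged times time gives 0.803: this is the lifetime count, the substrate's lifetimes reckoned pseudo-first-order, with the reagent held at its charge. Friday's last row stands at 0.722, so south-west is slightly further along despite its shorter time, because its rate constant gains more than its time loses. North reaches 1.74 against 1.70 for Saturday's, its longer time and its smaller rate constant nearly cancelling.

With these charges, half of the substrate is gone at a count of 0.925. South-west falls below that mark and north above it. My reckoning leaves 53.8% substrate in south-west and 33.2% in north. Deducting Saturday's follow-on products unchanged gives north 55.8% first product.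

The forecast names substrate at 55% for south-west and first product at 58% for north. Its north figure stands above mine, since it takes smaller follow-on losses at the lower temperature: they “appear more temperature-sensitive than the first step”.

The flasks give substrate at 54.8% in south-west and first product at 58.8% in north.

    substrate + reagent → first product (k = 0.00983 M⁻¹ h⁻¹, Ea = 77.0 kJ mol⁻¹)
    reagent + first product → double product (k = 7.55 × 10⁻⁴ M⁻¹ h⁻¹, Ea = 93.0 kJ mol⁻¹)
    reagent + double product ⇌ tris adduct (K = 0.727 M⁻¹, k = 0.0130 M⁻¹ h⁻¹, Ea = 75.0 kJ mol⁻¹, ΔH = −4.00 kJ mol⁻¹)
    first product + capture agent → trapped intermediate (k = 0.0262 M⁻¹ h⁻¹, Ea = 75.0 kJ mol⁻¹)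
    (constants at 25 °C)

South-west's count of 0.803 lies under the mark of 0.925, and its substrate stands at 54.8% against 42.3% first product. In south-west at 2.50 d, first product is made 6.69 times faster than it is used up, each step taken net. The south-west call turns with more count: read at 4.0 d, the same flask has a count of 1.28, above the mark, and first product leads with 52.6% against 42.3% substrate.

The numbers in the tables were generated by integration for substances that don't exist; scatter was added.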